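## Retrosynthetic overview

1. Numbering: the ring is C2–C3–C4–C5–C6 (C5 bears CH3 and OH, C2 bears the carbinol carbon C1, C6 bears chain carbon C7); the target is all-E (2R,5R,6R), with C1, C7 and the C5 methyl on one ring face and the C5 hydroxyl on the other.
2. C7=C8 is cut by Julia–Kocienski olefination of a C10 end-group tetrazolyl sulfone (carbanion at C7, so the crowded all-cis C6 centre is never α to a carbonyl) with apo-8'-lycopenal, itself from a mono-Wittig reaction of crocetindialdehyde with a geranyl ylide.
3. The sulfone comes from a cis-fused γ-lactone that ties C7 (as C=O) to the C1 oxygen; the lactone comes from C5-hydroxyl-directed hydrogenation of the C2=C6 bond of a bicyclic butenolide, which sets C2 and C6.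
4. The butenolide is made in one operation: enantioselective cobalt-homoenolate [3+2] annulation of 1-methylcyclopropanol with a 4-silyloxy-2-ynoate (bonds C3–C2 and C6–C5, stereocentre C5), then lactonisation. Ring order: cyclopentene first, then the temporary lactone, which hydride opens again.
5. Enabling feature: ring atoms C3–C4–C5(CH3)(OH) are a ring-opened 1-methylcyclopropanol (a β-metallated butanone), and ring atoms C2 and C6 with their cis exocyclic carbons C1 (carbinol) and C7 (raised to the carboxyl level) are a 2-ynoate.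

Key step: step 2

Assumption: the sense of induction of a chiral diphosphine on cobalt in step 2 cannot be assigned in advance; a first run settles the choice of QuinoxP* enantiomer.

## Route

Step 1
Reactants: 1 2-methyl-2-(trimethylsilyloxy)but-3-yne
Product: 2 methyl 4-methyl-4-(trimethylsilyloxy)pent-2-ynoate
Conditions: n-BuLi, THF, −78 °C; then ClCO2Me, −78 °C → 0 °C
Reagents that add atoms: methyl chloroformate, COC(=O)Cl
Why: Deprotonation of the terminal alkyne and C-acylation of the acetylide anion with a chloroformate is the standard route to 2-ynoates, and the tertiary silyl ether is inert to n-BuLi at −78 °C.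

Step 2
Reactants: 2 methyl 4-methyl-4-(trimethylsilyloxy)pent-2-ynoate; 3 1-methylcyclopropan-1-ol
Product: 6 (R)-6-hydroxy-3,3,6-trimethyl-3,4,5,6-tetrahydro-1H-cyclopenta[c]furan-1-one (bicyclic butenolide), via silyl ether cyclopentenol ester 4 (not isolated), via hydroxy ester 5 (not isolated)
Conditions: CoBr2 (10 mol %), QuinoxP* (12 mol %, of the handedness that delivers the R carbinol), Zn dust (20 mol %), DABCO (20 mol %), MeCN, 60 °C; then K2CO3 (cat.), MeOH, rt
Reagents that add atoms: none
Why: Proposed new method: Zn reduces CoBr2/diphosphine to monovalent cobalt, whose alkoxide of 3 undergoes strain-driven β-carbon elimination to the cobalt homoenolate Co–CH2CH2C(O)CH3; syn migratory insertion of ynoate 2 delivers the alkyl carbon to the β-alkyne carbon (conjugate sense, forming C3–C2) and leaves cobalt on the α-carbon cis to the ketone arm, and this alkenylcobalt (cobalt allenolate) adds to the methyl ketone (forming C6–C5) before protonolysis by further 3 turns the cycle over. The closest known reaction types are the cobalt–diphosphine-catalysed [3+2] annulation of cyclopropanols with unactivated internal alkynes and rhodium-catalysed enantioselective [3+2] annulations that end with alkenyl-metal addition to a ketone; the electron-poor 2-ynoate partner and asymmetric induction with a 1-alkylcyclopropanol are the new elements. The cyclopentene closes by 5-exo-trig attack of the alkenyl carbon C6 on the ketone carbonyl C5, an intramolecular 1,2-insertion into the Co–C bond. The only new stereocentre, C5, is set in this carbonyl insertion by the C2-symmetric P-stereogenic diphosphine, which differentiates the ketone faces (methyl versus ring methylene) in the compact cobaltacyclic transition state. The step needs regioselectivity (the ester makes C2 the electrophilic alkyne carbon, and the silyl ether blocks alkoxide-directed and retro-alkynylation pathways), annulation rather than protodemetalation (MeCN medium and proximity of the ketone) and enantioselectivity (ligand). Methanolysis of the silyl ether then lets the tertiary hydroxyl, held cis to the ester on the ring alkene, close the butenolide that ties C1 to C7 for the following steps.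

Step 3
Reactants: 6 (R)-6-hydroxy-3,3,6-trimethyl-3,4,5,6-tetrahydro-1H-cyclopenta[c]furan-1-one
Product: 7 (3aR,6R,6aR)-6-hydroxy-3,3,6-trimethylhexahydro-1H-cyclopenta[c]furan-1-one (cis-fused lactone; lactone ring and C6 methyl on the same face, hydroxyl on the other)
Conditions: [Ir(cod)(PCy3)(py)]PF6 (5 mol %), H2 (10 bar), CH2Cl2, rt
Reagents that add atoms: none
Why: Hydroxyl-directed homogeneous hydrogenation with a cationic iridium catalyst should deliver both hydrogens to the tetrasubstituted C2=C6 bond from the face of the bound C5 hydroxyl, so that C1, C7 and the C5 methyl end up together on the opposite face, while the cis ring fusion is obligatory and a homogeneous catalyst avoids allylic C–O hydrogenolysis.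

Step 4
Reactants: 7 (3aR,6R,6aR)-6-hydroxy-3,3,6-trimethylhexahydro-1H-cyclopenta[c]furan-1-one
Product: 8 (1R,2S,3R)-2-(hydroxymethyl)-3-(2-hydroxypropan-2-yl)-1-methylcyclopentan-1-ol
Conditions: LiAlH4, THF, 0 °C → rt; aq. NaOH work-up
Reagents that add atoms: none
Why: Hydride reduction of the γ-lactone to the diol opens the temporary ring without touching a stereocentre, because the intermediate aldehyde level at C7 is reduced faster than C6 can enolise.

Step 5
Reactants: 8 (1R,2S,3R)-2-(hydroxymethyl)-3-(2-hydroxypropan-2-yl)-1-methylcyclopentan-1-ol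
Product: 9 (1R,2R,3R)-3-(2-hydroxypropan-2-yl)-1-methyl-2-{[(1-phenyl-1H-tetrazol-5-yl)sulfanyl]methyl}cyclopentan-1-ol
Conditions: 1-phenyl-1H-tetrazole-5-thiol, PPh3, DIAD, THF, 0 °C → rt
Reagents that add atoms: 1-phenyl-1H-tetrazole-5-thiol, Sc1nnnn1-c1ccccc1
Why: Mitsunobu thioetherification is selective for the primary alcohol because tertiary alcohols are not displaced, and the acidic tetrazolethiol should outcompete the neighbouring tertiary hydroxyl as nucleophile.

Step 6
Reactants: 9 (1R,2R,3R)-3-(2-hydroxypropan-2-yl)-1-methyl-2-{[(1-phenyl-1H-tetrazol-5-yl)sulfanyl]methyl}cyclopentan-1-ol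
Product: 10 (1R,2R,3R)-3-(2-hydroxypropan-2-yl)-1-methyl-2-{[(1-phenyl-1H-tetrazol-5-yl)sulfonyl]methyl}cyclopentan-1-ol
Conditions: (NH4)6Mo7O24·4H2O (10 mol %), 30% aq. H2O2, EtOH, 0 °C → rt
Reagents that add atoms: hydrogen peroxide, OO
Why: Molybdate-catalysed peroxide oxidation of a tetrazolyl sulfide to the sulfone is the standard entry to Julia–Kocienski reagents and leaves tertiary alcohols untouched.

Step 7
Reactants: 10 (1R,2R,3R)-3-(2-hydroxypropan-2-yl)-1-methyl-2-{[(1-phenyl-1H-tetrazol-5-yl)sulfonyl]methyl}cyclopentan-1-ol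
Product: 11 1-phenyl-5-({(1R,2R,5R)-2-methyl-2-(trimethylsilyloxy)-5-[2-(trimethylsilyloxy)propan-2-yl]cyclopentyl}methylsulfonyl)-1H-tetrazole (bis-TMS ether of 10)
Conditions: TMSOTf, 2,6-lutidine, CH2Cl2, −78 °C → 0 °C
Reagents that add atoms: trimethylsilyl trifluoromethanesulfonate, C[Si](C)(C)OS(=O)(=O)C(F)(F)F
Why: Silyl triflate silylation of both tertiary hydroxyls with a hindered pyridine base, which does not deprotonate the sulfone, removes the alkoxides that would otherwise quench the carbanion or take over the tetrazole by Smiles transfer in step 10.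

Step 8
Reactants: 12 geranyl bromide ((2E)-1-bromo-3,7-dimethylocta-2,6-diene)
Product: 13 [(2E)-3,7-dimethylocta-2,6-dien-1-yl]triphenylphosphonium bromide
Conditions: PPh3, toluene, rt, dark
Reagents that add atoms: triphenylphosphine, c1ccc(cc1)P(c1ccccc1)c1ccccc1
Why: SN2 quaternisation of the primary allylic bromide at room temperature should retain the E geometry of the geranyl unit.

Step 9
Reactants: 13 [(2E)-3,7-dimethylocta-2,6-dien-1-yl]triphenylphosphonium bromide; 14 crocetindialdehyde ((2E,4E,6E,8E,10E,12E,14E)-2,6,11,15-tetramethylhexadeca-2,4,6,8,10,12,14-heptaenedial)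
Product: 15 apo-8'-lycopenal ((2E,4E,6E,8E,10E,12E,14E,16E,18E)-2,6,11,15,19,23-hexamethyltetracosa-2,4,6,8,10,12,14,16,18,22-decaenal)
Conditions: NaOMe, CH2Cl2/MeOH, 0 °C → rt, 14 in 2.5-fold excess (recovered); then I2 (cat.), CH2Cl2, daylight, rt
Reagents that add atoms: none
Why: Wittig olefination of one formyl group by the semistabilised allylic ylide is favoured over double reaction by the excess of dialdehyde, and iodine-catalysed equilibration should convert the new disubstituted double bond to E.

Step 10
Reactants: 11 bis-TMS sulfone; 15 apo-8'-lycopenal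
Product: 16 (all-E,2R,5R,6R)-1,5-bis(trimethylsilyloxy)-2,6-cyclolycopene (bis-TMS ether of the target)
Conditions: KN(SiMe3)2, THF, −78 °C; then 15, −78 °C → rt; aq. NH4Cl; Ar, dim light
Reagents that add atoms: none
Why: Julia–Kocienski olefination, in which the metalated tetrazolyl sulfone adds to the non-enolisable polyenal and the adduct collapses by Smiles rearrangement with loss of SO2 and tetrazololate, should give the C7=C8 bond mainly as E while C6 stays β to the carbanion and cannot epimerise.

Step 11
Reactants: 16 (all-E,2R,5R,6R)-1,5-bis(trimethylsilyloxy)-2,6-cyclolycopene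
Product: 17 (all-E,2R,5R,6R)-2,6-cyclolycopene-1,5-diol (target)
Conditions: PPTS (cat.), MeOH/CH2Cl2, 0 °C → rt; then heptane, reflux, Ar, dark; crystallisation
Reagents that add atoms: none
Why: Acid-catalysed methanolysis of the two tertiary trimethylsilyl ethers is mild enough for the polyene and the tertiary alcohols, and thermal equilibration with crystallisation of the all-E isomer is standard carotenoid practice for removing residual Z isomer.

## Compound list

1 | 2-methyl-2-(trimethylsilyloxy)but-3-yne | C#CC(C)(C)O[Si](C)(C)C | starting material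
2 | methyl 4-methyl-4-(trimethylsilyloxy)pent-2-ynoate | COC(=O)C#CC(C)(C)O[Si](C)(C)C | intermediate
3 | 1-methylcyclopropan-1-ol | CC1(O)CC1 | starting material
4 | methyl (R)-5-hydroxy-5-methyl-2-[2-(trimethylsilyloxy)propan-2-yl]cyclopent-1-ene-1-carboxylate | COC(=O)C1=C(C(C)(C)O[Si](C)(C)C)CC[C@@]1(C)O | intermediate
5 | methyl (R)-5-hydroxy-2-(2-hydroxypropan-2-yl)-5-methylcyclopent-1-ene-1-carboxylate | COC(=O)C1=C(C(C)(C)O)CC[C@@]1(C)O | intermediate
6 | (R)-6-hydroxy-3,3,6-trimethyl-3,4,5,6-tetrahydro-1H-cyclopenta[c]furan-1-one | O=C1OC(C)(C)C2=C1[C@](C)(O)CC2 | intermediate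
7 | (3aR,6R,6aR)-6-hydroxy-3,3,6-trimethylhexahydro-1H-cyclopenta[c]furan-1-one | O=C1OC(C)(C)[C@@H]2CC[C@@](C)(O)[C@H]12 | intermediate
8 | (1R,2S,3R)-2-(hydroxymethyl)-3-(2-hydroxypropan-2-yl)-1-methylcyclopentan-1-ol | OC[C@@H]1[C@H](C(C)(C)O)CC[C@@]1(C)O | intermediate
9 | (1R,2R,3R)-3-(2-hydroxypropan-2-yl)-1-methyl-2-{[(1-phenyl-1H-tetrazol-5-yl)sulfanyl]methyl}cyclopentan-1-ol | c1ccccc1-n1nnnc1SC[C@@H]1[C@H](C(C)(C)O)CC[C@@]1(C)O | intermediate
10 | (1R,2R,3R)-3-(2-hydroxypropan-2-yl)-1-methyl-2-{[(1-phenyl-1H-tetrazol-5-yl)sulfonyl]methyl}cyclopentan-1-ol | c1ccccc1-n1nnnc1S(=O)(=O)C[C@@H]1[C@H](C(C)(C)O)CC[C@@]1(C)O | intermediate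
11 | 1-phenyl-5-({(1R,2R,5R)-2-methyl-2-(trimethylsilyloxy)-5-[2-(trimethylsilyloxy)propan-2-yl]cyclopentyl}methylsulfonyl)-1H-tetrazole | c1ccccc1-n1nnnc1S(=O)(=O)C[C@@H]1[C@H](C(C)(C)O[Si](C)(C)C)CC[C@@]1(C)O[Si](C)(C)C | intermediate
12 | geranyl bromide, (2E)-1-bromo-3,7-dimethylocta-2,6-diene | CC(C)=CCC/C(C)=C/CBr | starting material
13 | [(2E)-3,7-dimethylocta-2,6-dien-1-yl]triphenylphosphonium bromide | CC(C)=CCC/C(C)=C/C[P+](c1ccccc1)(c1ccccc1)c1ccccc1.[Br-] | intermediate
14 | crocetindialdehyde, (2E,4E,6E,8E,10E,12E,14E)-2,6,11,15-tetramethylhexadeca-2,4,6,8,10,12,14-heptaenedial | O=C/C(C)=C/C=C/C(C)=C/C=C/C=C(C)/C=C/C=C(C)/C=O | starting material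
15 | apo-8'-lycopenal, (2E,4E,6E,8E,10E,12E,14E,16E,18E)-2,6,11,15,19,23-hexamethyltetracosa-2,4,6,8,10,12,14,16,18,22-decaenal | CC(C)=CCC/C(C)=C/C=C/C(C)=C/C=C/C(C)=C/C=C/C=C(C)/C=C/C=C(C)/C=O | intermediate
16 | (all-E,2R,5R,6R)-1,5-bis(trimethylsilyloxy)-2,6-cyclolycopene | CC(C)=CCC/C(C)=C/C=C/C(C)=C/C=C/C(C)=C/C=C/C=C(C)/C=C/C=C(C)/C=C/[C@@H]1[C@H](C(C)(C)O[Si](C)(C)C)CC[C@@]1(C)O[Si](C)(C)C | intermediate
17 | (all-E,2R,5R,6R)-2,6-cyclolycopene-1,5-diol | CC(C)=CCC/C(C)=C/C=C/C(C)=C/C=C/C(C)=C/C=C/C=C(C)/C=C/C=C(C)/C=C/[C@@H]1[C@H](C(C)(C)O)CC[C@@]1(C)O | target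

## Step count and risks

Total step count: 11. Longest linear sequence: 9 steps (steps 1–7, 10 and 11); steps 8 and 9 form the second branch.

Steps most likely to fail:

1. Step 2 (proposed new method). What may go wrong: insertion of the ynoate in the reverse sense, protonolysis of the alkenylcobalt before it reaches the ketone (giving an open-chain alkenyl ketone), or weak facial discrimination in the carbonyl insertion. The fallback sets out from 2 and comes back at 4, using known chemistry. The zinc homoenolate bis[2-(ethoxycarbonyl)ethyl]zinc F1 is prepared from [(1-ethoxycyclopropyl)oxy]trimethylsilane and ZnCl2 in Et2O and added to ynoate 2 in THF/HMPA with CuBr·SMe2 (cat.). Conjugate addition to the β-carbon and Dieckmann-type closure of the resulting allenoate onto the ethyl ester should give methyl 5-oxo-2-[2-(trimethylsilyloxy)propan-2-yl]cyclopent-1-ene-1-carboxylate F2; this is the known formal [3+2] cyclopentenone annulation of zinc homoenolates with acetylenic esters and forms the same two ring bonds. Enantioselective 1,2-addition of ZnMe2 to the ring ketone of F2, promoted by Ti(OiPr)4 and a trans-cyclohexane-1,2-diamine-derived bis(hydroxycamphorsulfonamide) ligand, should then give 4. This is a known method for tertiary allylic alcohols from 2-substituted cyclic enones, and conjugate addition is blocked by the fully substituted β-carbon. Compound 4 is isolated and treated with K2CO3/MeOH as in the second stage of step 2.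

2. Step 3. What may go wrong: slow turnover on the tetrasubstituted, electron-poor alkene with deactivation of the catalyst, or hydrogen delivery that escapes control by the hydroxyl. The fallback sets out from 6 and comes back at 8, with the order of the two reductions reversed. The butenolide carbonyl is reduced first with iBu2AlH (CH2Cl2, −78 °C → 0 °C) to (R)-2-(hydroxymethyl)-3-(2-hydroxypropan-2-yl)-1-methylcyclopent-2-en-1-ol F3. Its electron-rich tetrasubstituted alkene binds the cationic iridium catalyst more strongly. Hydroxyl-directed hydrogenation of F3 ([Ir(cod)(PCy3)(py)]PF6, H2, CH2Cl2, rt), in which the ring hydroxyl at C5 is the only director that distinguishes the two faces, should then give 8 directly by syn addition.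

3. Step 10. What may go wrong: slow addition of the β-branched sulfonyl carbanion to the polyenal, self-condensation of the sulfone, or loss of a silyl group followed by transfer of the tetrazole to the C5 alkoxide. The fallback sets out from 7 and 15 and comes back at 17, with the polarity of the C7=C8 union reversed. Lactone 7 is reduced with iBu2AlH (CH2Cl2, −78 °C) to the lactol (3aR,6R,6aR)-3,3,6-trimethylhexahydro-1H-cyclopenta[c]furan-1,6-diol F4. Aldehyde 15 is reduced (NaBH4, MeOH/THF, 0 °C) to apo-8'-lycopenol F5, which is converted with PPh3·HBr (MeOH/CH2Cl2, rt) into (apo-8'-lycopenyl)triphenylphosphonium bromide F6. Wittig olefination of F4, which supplies the C7 aldehyde by ring–chain tautomerism, with the ylide from F6 (NaOMe, CH2Cl2/MeOH, 0 °C → rt), followed by the thermal equilibration of step 11, should give 17 without protecting groups. The price is that C6 is briefly α to a formyl group, so base strength and contact time must be kept low.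

## Further compounds

F1 | step 2 | bis[2-(ethoxycarbonyl)ethyl]zinc | CCOC(=O)CC[Zn]CCC(=O)OCC
F2 | step 2 | methyl 5-oxo-2-[2-(trimethylsilyloxy)propan-2-yl]cyclopent-1-ene-1-carboxylate | COC(=O)C1=C(C(C)(C)O[Si](C)(C)C)CCC1=O
F3 | step 3 | (R)-2-(hydroxymethyl)-3-(2-hydroxypropan-2-yl)-1-methylcyclopent-2-en-1-ol | OCC1=C(C(C)(C)O)CC[C@@]1(C)O
F4 | step 10 | (3aR,6R,6aR)-3,3,6-trimethylhexahydro-1H-cyclopenta[c]furan-1,6-diol (lactol, both anomers) | OC1OC(C)(C)[C@@H]2CC[C@@](C)(O)[C@H]12
F5 | step 10 | apo-8'-lycopenol, (2E,4E,6E,8E,10E,12E,14E,16E,18E)-2,6,11,15,19,23-hexamethyltetracosa-2,4,6,8,10,12,14,16,18,22-decaen-1-ol | CC(C)=CCC/C(C)=C/C=C/C(C)=C/C=C/C(C)=C/C=C/C=C(C)/C=C/C=C(C)/CO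
F6 | step 10 | (apo-8'-lycopenyl)triphenylphosphonium bromide | CC(C)=CCC/C(C)=C/C=C/C(C)=C/C=C/C(C)=C/C=C/C=C(C)/C=C/C=C(C)/C[P+](c1ccccc1)(c1ccccc1)c1ccccc1.[Br-]
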